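**Remarks on the chemistry (assumptions).** The SMILES has no descriptor for the hindered C4–N1′ axis, so the target is taken as drawn; if the axis is configurationally stable, the route gives the racemate. Compounds 1 and 8 are taken as purchasable.

Ring letters: ring A is the benzene ring of the methoxyindole (C3a, C4–C7, C7a), ring B its pyrrole ring, ring C the pyrrole ring of the N-linked indole (N1′, C2′, C3′), and ring D its benzene ring.

## The problem

Rivularin B is a 1′,4-linked biindole: N1′ of a 3,5-dibromoindole is bonded to C4 of a 3,5-dibromo-7-methoxy-1H-indole. The C4–N1′ bond sits between C5–Br and the ring fusion C3a with its peri C3–Br, so it is a di-ortho-flanked N-aryl bond. Any metal-mediated way of making it must also tell apart several carbon–halogen bonds. The bromine at C5 is meta to the methoxy group, on a benzene ring where electrophilic substitution does not go there: after the two C3 positions, an electrophile takes C2 or C6. Four C–Br bonds rule out late lithiation, hydrogenation, dissolving metals and zerovalent palladium, and the two C3 bromides are the most labile (acid, light, reductants), so they must come last. There are no stereocentres.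

The feature that the plan uses lies in ring A. C4 (bearing N1′) and C7 (bearing OMe) are para, and C5 is the neighbour of C4. Ring A is therefore the aromatized condensation product of a secondary amine with a C4 ketone / C7 dimethyl ketal (a quinone monoketal). In the saturated parent of that ketone, C5 is the only enolizable α-carbon. N1′ belongs to ring C, which can be carried as an indoline; its C2′H2–C3′H2 unit supplies exactly the two hydrogens that take ring A from the quinone level to the arene level.

## Retrosynthesis

**13 to 12.** The C3–Br and C3′–Br bonds are cut first. Both carbons are enamine β-positions and the most nucleophilic sites of 12, so a twofold electrophilic bromination directs itself. Placing it last keeps the labile bromides out of every other step. The forward reaction must stop at two bromines.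

**12 to 11.** The N1–H is traced back to N1–tosyl. The sulfonyl group is needed earlier: it stops N1 from donating into the C4 carbonyl, it protects ring B from bromine and from the trivalent iodine oxidant, and it is removable by hydroxide without touching C–Br.

**11 to 7 + 8 (key cut).** The C4–N1′ bond is cut, and at the same time ring A is taken back to the quinone monoketal 7 and ring C to 5-bromoindoline 8. Cutting the same bond as aryl halide plus indole N–H would need a metal and a halogen at C4 next to C5–Br. This cut instead needs only a carbonyl at C4, and the C7 methoxy group is what remains of the ketal. Compound 8 is commercial and already carries the C5′ bromine, and 7 is a bicyclic compound with one bromine. The forward reaction must condense a hindered ketone with a weakly basic amine and then aromatize two rings through intermediates 9 and 10.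

**7 to 5.** Both C7–O bonds are cut. The para-unsubstituted phenol 5 is oxidized twice in methanol, through the p-methoxyphenol 6. The ortho positions are blocked by bromine at C5 and by the ring fusion at C3a, so only C7 is open.

**5 to 3 to 2 to 1.** The C5–Br bond is cut at the level of the saturated ketone. Geminal dibromination of 2 at C5, the only enolizable carbon, gives 3. Loss of HBr gives the dienone 4, which tautomerizes to 5, so the position of bromine is fixed by enol chemistry and not by aromatic substitution. Ketone 1 is a commercial building block.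

## Roads not taken

**Alternative 1:** the most obvious cut, C4–N1′ as aryl halide plus indole N–H. The forward step is a CuI/diamine Ullmann–Goldberg or a zerovalent-palladium Buchwald–Hartwig N-arylation of 5-bromo-1H-indole A1 with 4-iodo-7-methoxy-1-tosyl-1H-indole A2, giving 5-bromo-1-(7-methoxy-1-tosyl-1H-indol-4-yl)-1H-indole A3, followed by bromination.
- The metal must choose the peri-hindered C4–I of A2 over the unhindered C5–Br of A1, so self-coupling of A1 competes.
- A3 has no bromine at C5, and later electrophilic bromination goes to C3, C3′ and then C2 or C6, not to C5.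
- Carrying a C5–Br on A2 would make the coupling site di-ortho-substituted and add one more competing C–Br bond.
- The chosen plan uses no metal and sets C5–Br by enolization.

**Alternative 2:** ring B made last by a Bartoli indole synthesis (cut C3–C3a and N1–C2). C4 is meta to the nitro group, so SNAr is not available. A1 would be joined by Cu-catalysed N-arylation to 1-bromo-2-iodo-5-methoxy-4-nitrobenzene A4 to give 5-bromo-1-(2-bromo-4-methoxy-5-nitrophenyl)-1H-indole A5, and a vinyl Grignard reagent would then convert A5 into 12.
- On paper this is no longer than the chosen route.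
- Its weakest step comes last: the Bartoli [3,3] shift relies on a bulky ortho group, methoxy is a weak one, and the new C3–C3a bond forms next to the carbon bearing the N-indolyl group.
- Three equivalents of Grignard reagent meet a nitroarene with two C–Br bonds.
- A4 is not a commodity and needs its own regiocontrolled synthesis, and the coupling still needs iodine/bromine discrimination beside an ortho bromine.

**Alternative 3:** an aryne that takes up C4–N and C5–Br in one operation. 7-Methoxy-1-tosyl-5-(trimethylsilyl)-1H-indol-4-yl trifluoromethanesulfonate A6 would give, with fluoride, the 4,5-indolyne A7, to be trapped by the anion of A1 and then by an electrophilic bromine source.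
- The groups beside the triple bond decide the regiochemistry. On one side is the ring fusion C3a, whose five-membered ring makes C5 the flatter, more electrophilic terminus. On the other is C6–H, with no inductive director, and the C7 methoxy is one carbon too far.
- The nitrogen would therefore add mainly at C5 and bromine at C4, giving the inverse isomer 4-bromo-5-(5-bromo-1H-indol-1-yl)-7-methoxy-1-tosyl-1H-indole A8.
- A6 needs a long run-up, and the bromine source would also attack C3 of the indolide.
- The chosen plan fixes both positions by the connectivity of a ketone.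

Key step: step 5

## Route

Step 1
Reactants: 1 1,5,6,7-tetrahydro-4H-indol-4-one
Product: 2 1-tosyl-1,5,6,7-tetrahydro-4H-indol-4-one
Conditions: NaH, TsCl, THF, 0 °C to rt
Reagents that add atoms: p-toluenesulfonyl chloride, Cc1ccc(S(=O)(=O)Cl)cc1
Why: N-sulfonylation of the vinylogous-amide N–H after deprotonation; the tosyl group stops N1 from donating into the C4 carbonyl and shields ring B from electrophiles in steps 2, 4 and 5.

Step 2
Reactants: 2 1-tosyl-1,5,6,7-tetrahydro-4H-indol-4-one
Product: 3 5,5-dibromo-1-tosyl-1,5,6,7-tetrahydro-4H-indol-4-one
Conditions: Br2 (2.1 equiv), HBr (cat.), AcOH–CH2Cl2, 0 °C to rt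
Reagents that add atoms: bromine, BrBr
Why: Acid-catalysed α-halogenation of a ketone through its enol; C5 is the only enolizable α-carbon of 2 (C3a belongs to ring B), so both bromine atoms go to C5, and the N-sulfonyl-3-acylpyrrole ring is too electron-poor to compete.

Step 3
Reactants: 3 5,5-dibromo-1-tosyl-1,5,6,7-tetrahydro-4H-indol-4-one
Product: 5 5-bromo-1-tosyl-1H-indol-4-ol, via bromodienone tautomer 4 (not isolated)
Conditions: DBU (2.2 equiv), MeCN, 0 °C to rt; aq. NH4Cl
Reagents that add atoms: none
Why: E2 dehydrobromination across C5–C6 gives the dienone 4, the keto tautomer of a phenol, which enolizes at once through C7–H to aromatic ring A; this is the established 2,2-dibromo-1-tetralone to 2-bromo-1-naphthol aromatization and it fixes bromine at C5 without any aromatic substitution.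

Step 4
Reactants: 5 5-bromo-1-tosyl-1H-indol-4-ol
Product: 7 5-bromo-7,7-dimethoxy-1-tosyl-1,7-dihydro-4H-indol-4-one, via 5-bromo-7-methoxy-1-tosyl-1H-indol-4-ol 6 (not isolated)
Conditions: PhI(OAc)2 (2.2 equiv), MeOH, 0 °C to rt; NaHCO3 quench
Reagents that add atoms: methanol, CO
Why: Oxidative dearomatization of a phenol by a trivalent iodine reagent in methanol, the p-quinone monoketal synthesis known for para-unsubstituted phenols and 1-naphthols; the first equivalent puts methanol at C7, para to the hydroxyl, giving 6 after tautomerization, and the second turns this p-methoxyphenol into ketal 7, the ortho positions being closed by bromine (C5) and the ring fusion (C3a).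

Step 5
Reactants: 7 5-bromo-7,7-dimethoxy-1-tosyl-1,7-dihydro-4H-indol-4-one; 8 5-bromoindoline
Product: 11 5-bromo-1-(5-bromo-7-methoxy-1-tosyl-1H-indol-4-yl)-1H-indole, via quinoid iminium benzoate 9 (not isolated), via N-aryl-3H-indolium benzoate 10 (not isolated)
Conditions: PhCO2H (0.3 equiv), 4 Å molecular sieves, toluene, 100 °C
Reagents that add atoms: none
Why: Proposed new method: acid-catalysed condensation of the secondary amine 8 with the C4 carbonyl of 7 gives the quinoid iminium ion 9, whose only α-hydrogens are those at C2′, because C5 carries bromine and C3a is part of ring B; loss of a C2′ proton gives azomethine-ylide character at C4, and this electron pair expels methoxide from C7 through the C5=C6 bond (a vinylogous E1cB elimination), which aromatizes ring A and leaves the 3H-indolium ion 10, and loss of a C3′ proton from 10 then aromatizes ring C to give 11. The closest known reaction type is the carboxylic-acid-catalysed redox amination of indolines with aldehydes and ketones, where the same iminium and azomethine-ylide sequence gives an N-substituted indole, combined here with the aromatization of quinone-monoketal condensation products by loss of methanol. The step is redox-neutral, since the two hydrogens of C2′ and C3′ pay for the change of ring A from the quinone to the arene level, so no metal and no oxidant meets the C–Br bonds. No ring is closed and no stereocentre is formed; two rings are aromatized, and that is the driving force. The selectivity needed is 1,2-addition at C4 against conjugate addition at C6, which after loss of methanol would give a 6-amino-4-hydroxyindole. C6 lies between the quaternary ketal carbon and C5–Br, the α-bromine and the N-sulfonyl group raise the electrophilicity of C4=O, and removal of water pulls the reversible carbonyl addition forward. The methoxy group of the target is the ketal oxygen that is not expelled, so C7–OMe and C4–N end up para by construction.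

Step 6
Reactants: 11 5-bromo-1-(5-bromo-7-methoxy-1-tosyl-1H-indol-4-yl)-1H-indole
Product: 12 5-bromo-1-(5-bromo-7-methoxy-1H-indol-4-yl)-1H-indole
Conditions: KOH, THF–MeOH–H2O, 50 °C
Reagents that add atoms: none
Why: Hydroxide cleaves the N–S bond of an N-sulfonylindole by attack at sulfur with indolide as leaving group, helped here by the peri methoxy group at C7; aryl bromides and the N-aryl bond are inert to these conditions.

Step 7
Reactants: 12 5-bromo-1-(5-bromo-7-methoxy-1H-indol-4-yl)-1H-indole
Product: 13 3,5-dibromo-4-(3,5-dibromo-1H-indol-1-yl)-7-methoxy-1H-indole (Rivularin B)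
Conditions: NBS (2.05 equiv), DMF, −20 to 0 °C, dark
Reagents that add atoms: N-bromosuccinimide, O=C1CCC(=O)N1Br
Why: Electrophilic bromination at the enamine-type β-carbons C3 and C3′, the two most nucleophilic positions of 12; two equivalents at low temperature should stop before C2, C2′ or C6 react, and the two most labile C–Br bonds are made last.

## Compound list

1 | 1,5,6,7-tetrahydro-4H-indol-4-one | O=C1CCCc2[nH]ccc21 | starting material
2 | 1-tosyl-1,5,6,7-tetrahydro-4H-indol-4-one | O=C1CCCc2c1ccn2S(=O)(=O)c1ccc(C)cc1 | intermediate
3 | 5,5-dibromo-1-tosyl-1,5,6,7-tetrahydro-4H-indol-4-one | O=C1c2ccn(S(=O)(=O)c3ccc(C)cc3)c2CCC1(Br)Br | intermediate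
4 | 5-bromo-1-tosyl-1,7-dihydro-4H-indol-4-one (bromodienone tautomer) | O=C1C(Br)=CCc2c1ccn2S(=O)(=O)c1ccc(C)cc1 | intermediate
5 | 5-bromo-1-tosyl-1H-indol-4-ol | Oc1c(Br)ccc2c1ccn2S(=O)(=O)c1ccc(C)cc1 | intermediate
6 | 5-bromo-7-methoxy-1-tosyl-1H-indol-4-ol | COc1cc(Br)c(O)c2ccn(S(=O)(=O)c3ccc(C)cc3)c12 | intermediate
7 | 5-bromo-7,7-dimethoxy-1-tosyl-1,7-dihydro-4H-indol-4-one | COC1(OC)C=C(Br)C(=O)c2ccn(S(=O)(=O)c3ccc(C)cc3)c21 | intermediate
8 | 5-bromoindoline | Brc1ccc2NCCc2c1 | starting material
9 | 5-bromo-1-(5-bromo-7,7-dimethoxy-1-tosyl-1,7-dihydro-4H-indol-4-ylidene)indolin-1-ium benzoate | COC1(OC)C=C(Br)C(=[N+]2CCc3cc(Br)ccc32)c2ccn(S(=O)(=O)c3ccc(C)cc3)c21.[O-]C(=O)c1ccccc1 | intermediate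
10 | 5-bromo-1-(5-bromo-7-methoxy-1-tosyl-1H-indol-4-yl)-3H-indol-1-ium benzoate | COc1cc(Br)c([N+]2=CCc3cc(Br)ccc32)c2ccn(S(=O)(=O)c3ccc(C)cc3)c12.[O-]C(=O)c1ccccc1 | intermediate
11 | 5-bromo-1-(5-bromo-7-methoxy-1-tosyl-1H-indol-4-yl)-1H-indole | COc1cc(Br)c(-n2ccc3cc(Br)ccc32)c2ccn(S(=O)(=O)c3ccc(C)cc3)c12 | intermediate
12 | 5-bromo-1-(5-bromo-7-methoxy-1H-indol-4-yl)-1H-indole | COc1cc(Br)c(-n2ccc3cc(Br)ccc32)c2cc[nH]c12 | intermediate
13 | 3,5-dibromo-4-(3,5-dibromo-1H-indol-1-yl)-7-methoxy-1H-indole (Rivularin B) | COc1cc(Br)c(-n2cc(Br)c3cc(Br)ccc32)c2c(Br)c[nH]c12 | target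

## Step count and risks

Total: 7 steps. Longest linear sequence: 7 steps (1 to 13); compound 8 enters at step 5.

**Step 5 (key step, proposed new method).** The most likely failure is amination at the wrong carbon, by conjugate addition of the amine at C6 followed by loss of methanol. Others are hydrolysis of the ketal by the water of condensation, after which the quinone would oxidize the indoline, or failure of the hindered, bromine-flanked carbonyl to condense at all. Sulfonyl transfer from N1 to the amine is a lesser concern.

Fallback (known chemistry, from 8, returning at 12, so step 6 is skipped): 8 is dehydrogenated with MnO2 in CH2Cl2 to 5-bromo-1H-indole F1. F1 is N-arylated by SNAr (Cs2CO3, DMSO, 80 °C) with 3-bromo-2-fluoro-5-methoxybenzaldehyde F2, a catalogue building block whose fluorine is ortho to the formyl group, to give 3-bromo-2-(5-bromo-1H-indol-1-yl)-5-methoxybenzaldehyde F3. Hemetsberger–Knittel indole synthesis follows: condensation with methyl azidoacetate (NaOMe, MeOH, −10 °C) gives methyl (Z)-2-azido-3-[3-bromo-2-(5-bromo-1H-indol-1-yl)-5-methoxyphenyl]acrylate F4. Thermolysis in xylene gives methyl 5-bromo-4-(5-bromo-1H-indol-1-yl)-7-methoxy-1H-indole-2-carboxylate F5; the nitrene can insert only at the one free ortho C–H, which becomes C7a. Saponification (LiOH, THF–H2O) gives 5-bromo-4-(5-bromo-1H-indol-1-yl)-7-methoxy-1H-indole-2-carboxylic acid F6, and decarboxylation (Cu powder, quinoline, 200 °C) gives 12.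

**Step 3 (with step 2).** One bromine may be lost reductively, by attack of bromide or the base on bromine of the gem-dibromide instead of removal of the C6 proton, so that aromatization gives a phenol without C5–Br. Incomplete second bromination in step 2 leads to the same result.

Fallback (from 2, returning at 5): monobromination with CuBr2 in EtOAc–CHCl3 at reflux gives racemic 5-bromo-1-tosyl-1,5,6,7-tetrahydro-4H-indol-4-one F7. Dehydrobromination (Li2CO3, LiBr, DMF, 120 °C) gives 1-tosyl-1H-indol-4-ol F8. Amine-mediated ortho-bromination of the phenol (NBS, catalytic i-Pr2NH, CH2Cl2, 0 °C) then gives 5; the bromine is now placed by directed aromatic substitution instead of enol chemistry.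

**Step 4.** Methanol may attack the bromine-bearing ortho carbon, the second oxidation may be slow, or the ketal may hydrolyse and over-oxidize to the quinone.

Fallback (from 2, returning at 7): through F7 and F8 as above. The bromine-free phenol F8 is oxidized with PhI(OAc)2 in MeOH to 7,7-dimethoxy-1-tosyl-1,7-dihydro-4H-indol-4-one F9. C5–Br is then introduced by the standard α-bromination of an enone, bromine addition to C5=C6 followed by dehydrobromination (Br2, CH2Cl2, 0 °C; then Et3N), to give 7. This moves the C–Br bond formation to after the oxidation and changes its mechanism.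

**Step 7.** Over-bromination at C2 or C6, or oxidative decomposition of the electron-rich free indole, may occur.

Fallback (from 11, returning at 13): bromination is done while N1 still carries the sulfonyl group, which tempers ring B. NBS (1 equiv, DMF, 0 °C) brominates C3′, then Br2 (CH2Cl2, rt) brominates C3 of the N-sulfonylindole, giving 3,5-dibromo-4-(3,5-dibromo-1H-indol-1-yl)-7-methoxy-1-tosyl-1H-indole F10. Detosylation with KOH in THF–MeOH–H2O gives 13.

## Further compounds

F1 | step 5 | 5-bromo-1H-indole | Brc1ccc2[nH]ccc2c1
F2 | step 5 | 3-bromo-2-fluoro-5-methoxybenzaldehyde | COc1cc(Br)c(F)c(C=O)c1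
F3 | step 5 | 3-bromo-2-(5-bromo-1H-indol-1-yl)-5-methoxybenzaldehyde | COc1cc(Br)c(-n2ccc3cc(Br)ccc32)c(C=O)c1
F4 | step 5 | methyl (Z)-2-azido-3-[3-bromo-2-(5-bromo-1H-indol-1-yl)-5-methoxyphenyl]acrylate | COC(=O)/C(N=[N+]=[N-])=C/c1cc(OC)cc(Br)c1-n1ccc2cc(Br)ccc21
F5 | step 5 | methyl 5-bromo-4-(5-bromo-1H-indol-1-yl)-7-methoxy-1H-indole-2-carboxylate | COC(=O)c1cc2c(-n3ccc4cc(Br)ccc43)c(Br)cc(OC)c2[nH]1
F6 | step 5 | 5-bromo-4-(5-bromo-1H-indol-1-yl)-7-methoxy-1H-indole-2-carboxylic acid | OC(=O)c1cc2c(-n3ccc4cc(Br)ccc43)c(Br)cc(OC)c2[nH]1
F7 | step 3 | 5-bromo-1-tosyl-1,5,6,7-tetrahydro-4H-indol-4-one (racemic) | O=C1c2ccn(S(=O)(=O)c3ccc(C)cc3)c2CCC1Br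
F8 | step 3 | 1-tosyl-1H-indol-4-ol | Oc1cccc2c1ccn2S(=O)(=O)c1ccc(C)cc1
F9 | step 4 | 7,7-dimethoxy-1-tosyl-1,7-dihydro-4H-indol-4-one | COC1(OC)C=CC(=O)c2ccn(S(=O)(=O)c3ccc(C)cc3)c21
F10 | step 7 | 3,5-dibromo-4-(3,5-dibromo-1H-indol-1-yl)-7-methoxy-1-tosyl-1H-indole | COc1cc(Br)c(-n2cc(Br)c3cc(Br)ccc32)c2c(Br)cn(S(=O)(=O)c3ccc(C)cc3)c12
A1 | alternative 1 | 5-bromo-1H-indole | Brc1ccc2[nH]ccc2c1
A2 | alternative 1 | 4-iodo-7-methoxy-1-tosyl-1H-indole | COc1ccc(I)c2ccn(S(=O)(=O)c3ccc(C)cc3)c12
A3 | alternative 1 | 5-bromo-1-(7-methoxy-1-tosyl-1H-indol-4-yl)-1H-indole | COc1ccc(-n2ccc3cc(Br)ccc32)c2ccn(S(=O)(=O)c3ccc(C)cc3)c12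
A4 | alternative 2 | 1-bromo-2-iodo-5-methoxy-4-nitrobenzene | COc1cc(Br)c(I)cc1[N+](=O)[O-]
A5 | alternative 2 | 5-bromo-1-(2-bromo-4-methoxy-5-nitrophenyl)-1H-indole | COc1cc(Br)c(-n2ccc3cc(Br)ccc32)cc1[N+](=O)[O-]
A6 | alternative 3 | 7-methoxy-1-tosyl-5-(trimethylsilyl)-1H-indol-4-yl trifluoromethanesulfonate | COc1cc([Si](C)(C)C)c(OS(=O)(=O)C(F)(F)F)c2ccn(S(=O)(=O)c3ccc(C)cc3)c12
A7 | alternative 3 | 7-methoxy-1-tosyl-4,5-didehydro-1H-indole (4,5-indolyne) | COC1=CC#CC2=C1N(S(=O)(=O)c1ccc(C)cc1)C=C2
A8 | alternative 3 | 4-bromo-5-(5-bromo-1H-indol-1-yl)-7-methoxy-1-tosyl-1H-indole | COc1cc(-n2ccc3cc(Br)ccc32)c(Br)c2ccn(S(=O)(=O)c3ccc(C)cc3)c12
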